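**Plan**
1. Retrosynthesis: the first cut is the C8'–C9' bond of the docosyl chain (C1' sits on pyrrole C3). It gives 9-(2-formyl-1H-pyrrol-3-yl)nonanoic acid and pentadecanoic acid, each cut carbon carrying a CO2H that is lost. The second cut is the pyrrole C3–C1' bond, back to 3-bromo-1H-pyrrole-2-carbaldehyde and non-8-enoic acid.
2. Forward: the pyrrole ring is bought with CHO on C2 and Br on C3, so its substitution pattern is fixed from the start. N-Boc protection, hydroboration/B-alkyl Suzuki–Miyaura coupling (C9 ester arm), one-pot removal of methyl ester and Boc, and last the union of the arm with the C14 tail.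
3. Enabling feature: C8' and C9' are both unbranched CH2 groups inside the polymethylene run, so each can be released as a primary alkyl radical from a carboxylate (two carbons of like polarity joined by a reductive radical coupling). C8' is insulated from the pyrrole ring by seven further CH2 groups, so no cyclisation competes. The C2 formyl group is a vinylogous formamide of N1 and should not be reduced, so the coupling can be the last step on unprotected material and gives the saturated chain with no later reduction.
4. Helpers: the two CO2H groups (activating groups, expelled as CO2 in the key step), the methyl ester and the N-Boc group (both removed in step 4).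
5. Stereochemistry: the target has no stereocentre and no stereogenic double bond, so none has to be set.

Key step: step 5

Assumption: compounds 1, 3 and 8 are taken as catalogue compounds; chain carbons are numbered C1' (on pyrrole C3) to C22'.

**Step 1**
Reactants: 1 3-bromo-1H-pyrrole-2-carbaldehyde
Product: 2 tert-butyl 3-bromo-2-formyl-1H-pyrrole-1-carboxylate
Conditions: Boc2O (1.2 equiv), DMAP (0.1 equiv), MeCN, rt
Reagents that add atoms: di-tert-butyl dicarbonate, CC(C)(C)OC(=O)OC(=O)OC(C)(C)C
Why: DMAP-catalysed N-acylation (carbamate protection) of the acidic pyrrole N–H should be clean; the Boc group suppresses the protodebromination and catalyst inhibition typical of N–H bromopyrroles in palladium couplings and activates C3–Br towards oxidative addition.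

**Step 2**
Reactants: 3 non-8-enoic acid
Product: 4 methyl non-8-enoate
Conditions: MeOH, H2SO4 (cat.), 50 °C
Reagents that add atoms: methanol, CO
Why: Fischer esterification masks the acidic proton that would otherwise consume 9-BBN in step 3; the isolated terminal alkene is inert to catalytic acid in methanol.

**Step 3**
Reactants: 4 methyl non-8-enoate; 2 tert-butyl 3-bromo-2-formyl-1H-pyrrole-1-carboxylate
Product: 6 tert-butyl 2-formyl-3-(9-methoxy-9-oxononyl)-1H-pyrrole-1-carboxylate, via B-alkyl-9-BBN ester 5 (not isolated)
Conditions: 4 (1.3 equiv), 9-BBN (1.2 equiv), THF, 0 °C to rt; then 2 (1.0 equiv), Pd(dppf)Cl2·CH2Cl2 (5 mol%), K3PO4 (3 equiv, 3 M aq), THF/DMF, rt to 45 °C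
Reagents that add atoms: none
Why: Anti-Markovnikov hydroboration of the terminal alkene with 9-BBN puts boron on the chain end (the ester is tolerated, and the alkene is in slight excess so that no B–H remains to reduce the formyl group); B-alkyl Suzuki–Miyaura coupling at the electron-poor C3–Br of 2 then forms the pyrrole C3–C1' bond without touching ester or aldehyde.

**Step 4**
Reactants: 6 tert-butyl 2-formyl-3-(9-methoxy-9-oxononyl)-1H-pyrrole-1-carboxylate
Product: 7 9-(2-formyl-1H-pyrrol-3-yl)nonanoic acid
Conditions: LiOH·H2O (4 equiv), THF/H2O (3:1), rt; then 1 M HCl to pH 3, 0 °C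
Reagents that add atoms: lithium hydroxide, [Li+].[OH-]
Why: Saponification of the methyl ester and hydroxide cleavage of the N-Boc carbamate (labile on a 2-acylpyrrole because the pyrrolide is a good leaving group) should unmask acid and N–H in one operation; the non-enolisable, vinylogous-formamide aldehyde is stable to dilute base and to the mild acidic work-up.

**Step 5**
Reactants: 7 9-(2-formyl-1H-pyrrol-3-yl)nonanoic acid; 8 pentadecanoic acid
Product: 11 3-docosyl-1H-pyrrole-2-carbaldehyde, via pyrrolylnonanoyl N-acyloxyphthalimide 9 (not isolated), via pentadecanoyl N-acyloxyphthalimide 10 (not isolated)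
Conditions: 7 (1 equiv), 8 (3 equiv), N-hydroxyphthalimide (4.2 equiv), DIC (4.2 equiv), THF, rt; then NiCl2·6H2O (20 mol%), 2,2':6',2''-terpyridine (20 mol%), AgNO3 (0.3 equiv), DMF, (+)Mg/(−)RVC, constant current, rt; 1 M HCl work-up
Reagents that add atoms: none
Why: Both acids are converted in the flask into N-acyloxyphthalimides 9 and 10; cathodically generated low-valent nickel–terpyridine transfers one electron to each ester, which fragments to phthalimide anion, CO2 and a primary alkyl radical, and nickel captures one radical, combines with the second and reductively eliminates the C8'–C9' bond while the magnesium anode supplies the electrons. The closest known reaction type is the nickel-electrocatalysed doubly decarboxylative C(sp3)–C(sp3) coupling of two redox-active esters, a reductive relative of the mixed Kolbe coupling that is known for primary–primary pairs of the fatty-acid type. The step closes no ring and creates no stereocentre. It needs cross- over homo-coupling, which is statistical and is secured by the three-fold excess of the cheap acid 8; the homodimer of the excess partner, a non-polar hydrocarbon, should be removed by chromatography. It also needs chemoselectivity, which the substrate secures: the N-acyloxyphthalimides are reduced far more easily than the C2 formyl group (a vinylogous formamide of N1), the N–H is not deprotonated by phthalimide anion, and the radical at C8' lies seven CH2 groups from the pyrrole ring, so no ring closure or addition to the heteroarene can compete.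

**Compound list**
1 | 3-bromo-1H-pyrrole-2-carbaldehyde | O=Cc1[nH]ccc1Br | starting material
2 | tert-butyl 3-bromo-2-formyl-1H-pyrrole-1-carboxylate | CC(C)(C)OC(=O)n1ccc(Br)c1C=O | intermediate
3 | non-8-enoic acid | C=CCCCCCCC(=O)O | starting material
4 | methyl non-8-enoate | C=CCCCCCCC(=O)OC | intermediate
5 | methyl 9-(9-borabicyclo[3.3.1]nonan-9-yl)nonanoate | COC(=O)CCCCCCCCB1C2CCCC1CCC2 | intermediate
6 | tert-butyl 2-formyl-3-(9-methoxy-9-oxononyl)-1H-pyrrole-1-carboxylate | COC(=O)CCCCCCCCc1ccn(C(=O)OC(C)(C)C)c1C=O | intermediate
7 | 9-(2-formyl-1H-pyrrol-3-yl)nonanoic acid | OC(=O)CCCCCCCCc1cc[nH]c1C=O | intermediate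
8 | pentadecanoic acid | CCCCCCCCCCCCCCC(=O)O | starting material
9 | 1,3-dioxoisoindolin-2-yl 9-(2-formyl-1H-pyrrol-3-yl)nonanoate | O=Cc1[nH]ccc1CCCCCCCCC(=O)ON1C(=O)c2ccccc2C1=O | intermediate
10 | 1,3-dioxoisoindolin-2-yl pentadecanoate | CCCCCCCCCCCCCCC(=O)ON1C(=O)c2ccccc2C1=O | intermediate
11 | 3-docosyl-1H-pyrrole-2-carbaldehyde | CCCCCCCCCCCCCCCCCCCCCCc1cc[nH]c1C=O | target

**Total step count:** 5. **Longest linear sequence:** 4 steps (steps 1, 3, 4, 5, or equally steps 2, 3, 4, 5).

**Steps most likely to fail**

Step 5. The two primary radicals may pair mainly with their own kind. The alkyl-nickel intermediate may instead undergo hydrodecarboxylation or β-hydride elimination, or the activated esters may hydrolyse before they are reduced. The fallback gives up the mid-chain union and attaches the whole chain at the ring. Setting out from 2, 1-docosene is hydroborated with 9-BBN (THF, 0 °C to rt) to B-docosyl-9-borabicyclo[3.3.1]nonane F1. F1 is coupled with 2 under the Suzuki–Miyaura conditions of step 3 to give tert-butyl 3-docosyl-2-formyl-1H-pyrrole-1-carboxylate F2. Methanolysis of the carbamate (K2CO3 cat., MeOH/THF, rt) then returns to the route at 11.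

Step 3. The bromopyrrole may undergo protodebromination. The Boc group may be lost early in the basic aqueous medium, so that the pyrrolide inhibits the catalyst. Residual B–H may reduce the formyl group. The fallback replaces hydroboration and the basic boron coupling by a base-free organozinc coupling. Setting out from 2 and commercial methyl 9-bromononanoate, zinc insertion (Zn dust, I2 cat., DMA, 80 °C) gives (9-methoxy-9-oxononyl)zinc bromide F3. Negishi coupling of F3 with 2 (Pd(OAc)2, SPhos, THF/DMA, rt to 40 °C) returns to the route at 6.

Step 4. Prolonged exposure of the deprotected pyrrolide aldehyde to hydroxide may lead to air oxidation or condensation, or the ester hydrolysis may stall. The fallback avoids strong base altogether. Setting out from 6, thermolysis (neat, 160 °C, argon) removes the Boc group to give methyl 9-(2-formyl-1H-pyrrol-3-yl)nonanoate F4. Enzymatic hydrolysis of the ester (pig liver esterase, pH 7.5 phosphate buffer/acetone, rt) then returns to the route at 7.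

**Further compounds**
F1 | step 5 | B-docosyl-9-borabicyclo[3.3.1]nonane | CCCCCCCCCCCCCCCCCCCCCCB1C2CCCC1CCC2
F2 | step 5 | tert-butyl 3-docosyl-2-formyl-1H-pyrrole-1-carboxylate | CCCCCCCCCCCCCCCCCCCCCCc1ccn(C(=O)OC(C)(C)C)c1C=O
F3 | step 3 | (9-methoxy-9-oxononyl)zinc bromide | COC(=O)CCCCCCCC[Zn]Br
F4 | step 4 | methyl 9-(2-formyl-1H-pyrrol-3-yl)nonanoate | COC(=O)CCCCCCCCc1cc[nH]c1C=O
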